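**Retrosynthetic overview**

1. The hydroperoxide is set last by SN2 peroxidation, with inversion, of a (14R)-allylic alcohol. The C13–C14 bond comes from a Ni/Cr coupling of the 2-iodoalkene 13 with the butenolide aldehyde 20, which is made from L-allylglycine.
2. Iodoalkene 13 comes from bis-lactone 6. The δ-lactone is taken to the lactol and then the alkyne (C16 added) and the iodoalkene; the γ-lactone is opened to the C18 methyl ester and the 6α-OH.
3. Bis-lactone 6 comes from δ-lactone acid 5 by carboxylate-directed C6–H lactonisation (C6–O bond, γ-lactone).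
4. Acid 5 comes from neoabietic acid in three steps: ozonolytic excision of C14–C17, methylenation of C8, acid δ-lactonisation onto C8.
5. Feature used: the ester carbon C18 on C4 (4α, equatorial, ring A) and the 6α-oxygen on C6 (ring B) are peri across C5, so they form a five-membered 18,6α-lactone (C18–O–C6–C5–C4). Ring order: A/B bought, δ-lactone, γ-lactone (key step), butenolide built separately.

Key step: step 4

Remark: labdane numbering is used (C18 = 4α-carboxyl carbon, C17 = methyl on C8, C16 = exocyclic methylene carbon, C14 = hydroperoxide carbon). Neoabietic acid is taken as a catalogue resin acid. Read from the SMILES, C14 and the butenolide carbon of the target are both S.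

**Route**

Step 1
Reactants: 1 neoabietic acid
Product: 3 8-oxo-14,15,16,17-tetranorlabdane-13,18-dioic acid, via keto aldehyde acid 2 (not isolated)
Conditions: O3, CH2Cl2/MeOH, −78 °C; Me2S, −78 °C → rt; then H5IO6, THF/H2O, rt
Reagents that add atoms: ozone O=[O+][O-]; water O
Why: Ozonolysis should cleave both double bonds of the conjugated 8(14),13(15)-diene (C15–C17 leave as acetone, C8 becomes the ketone), and periodate cleavage of the resulting α-keto aldehyde removes C14 and leaves C13 as the acid; C9 keeps the stable 9α-H configuration with the chain equatorial.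

Step 2
Reactants: 3 8-oxo-14,15,16,17-tetranorlabdane-13,18-dioic acid
Product: 4 14,15,16-trinorlabd-8(17)-ene-13,18-dioic acid
Conditions: Ph3PCH3Br (5 equiv), KOtBu (5 equiv), THF/DMSO, rt → 50 °C; aq HCl work-up
Reagents that add atoms: methyltriphenylphosphonium bromide C[P+](c1ccccc1)(c1ccccc1)c1ccccc1.[Br-]
Why: Wittig methylenation of the C8 ketone with excess ylide (two equivalents are used up by the carboxylic acids) should give the exocyclic 8(17)-alkene, as is usual for 8-oxo decalins of this type.

Step 3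
Reactants: 4 14,15,16-trinorlabd-8(17)-ene-13,18-dioic acid
Product: 5 13-oxo-8α,13-epoxy-14,15,16-trinorlabdan-18-oic acid
Conditions: TfOH (0.1 equiv), CH2Cl2, 0 °C → rt
Reagents that add atoms: none
Why: Acid-catalysed lactonisation of an unsaturated acid: Markovnikov protonation gives the tertiary C8 cation, which the C13 carboxyl should capture from the α face, anti to the axial C10 methyl, so that the C8–O bond is equatorial (8α) and the δ-lactone is trans-fused.

Step 4
Reactants: 5 13-oxo-8α,13-epoxy-14,15,16-trinorlabdan-18-oic acid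
Product: 6 13-oxo-8α,13-epoxy-14,15,16-trinorlabdane-18,6α-olide
Conditions: Fe(PDP)(MeCN)2(SbF6)2 (3 × 5 mol%; the enantiomer that matches acid 5), 50% H2O2 (3 × 1.2 equiv), MeCN, rt, no AcOH
Reagents that add atoms: none
Why: The C18 carboxylate binds iron in place of an added carboxylic acid, H2O2 is split to an iron(V)-oxo carboxylate, the oxo abstracts the equatorial 6α-hydrogen that lies peri to the equatorial C4 carboxyl, and the C6 radical recombines with the bound carboxylate oxygen (or with OH, followed by lactonisation of the 6α-hydroxy acid). The closest known reaction type is the carboxylic-acid-directed non-heme iron (PDP) C–H oxidation of acids to γ-lactones. The ring closed is the five-membered lactone C18–O–C6–C5–C4, formed by C6–O bonding to the tethered carboxylate, which corresponds to a 5-exo-trig acyl closure if the hydroxy acid intervenes. The new stereocentre C6 should be 6α-O because a γ-lactone from the 4α-carboxyl can span C4 and C6 only on the α face of the rigid trans-decalin. The step needs C6 to win over the other γ-carbon C2 and over undirected oxidation: a lactone to C2 would need a 1,3-diaxial bridge that the equatorial carboxyl cannot make, the δ-lactone oxygen deactivates C7 and C9, the carboxyl deactivates C3 and C5, and intramolecular delivery should outrun attack on the ring A methylenes. Acetic acid is left out so that the substrate is the only carboxylate ligand.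

Step 5
Reactants: 6 13-oxo-8α,13-epoxy-14,15,16-trinorlabdane-18,6α-olide
Product: 7 13-hydroxy-8α,13-epoxy-14,15,16-trinorlabdane-18,6α-olide (lactol, both C13 epimers)
Conditions: DIBAL-H (1.1 equiv), CH2Cl2, −78 °C; Rochelle salt
Reagents that add atoms: none
Why: Partial lactone reduction with DIBAL should take the δ-lactone, whose carbonyl carries a CH2 group, in preference to the γ-lactone carbonyl on the quaternary C4.

Step 6
Reactants: 7 13-hydroxy-8α,13-epoxy-14,15,16-trinorlabdane-18,6α-olide
Product: 8 8α-hydroxy-14,15-dinorlabd-13(16)-yne-18,6α-olide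
Conditions: dimethyl (1-diazo-2-oxopropyl)phosphonate, K2CO3, MeOH, 0 °C → rt
Reagents that add atoms: dimethyl (1-diazo-2-oxopropyl)phosphonate CC(=O)C(=[N+]=[N-])P(=O)(OC)OC
Why: Ohira–Bestmann (Seyferth–Gilbert) homologation of the hydroxy aldehyde in equilibrium with the lactol should give the terminal alkyne, adding C16 and freeing the tertiary 8α-OH.

Step 7
Reactants: 8 8α-hydroxy-14,15-dinorlabd-13(16)-yne-18,6α-olide
Product: 10 methyl 6α,8α-dihydroxy-14,15-dinorlabd-13(16)-yn-18-oate, via potassium hydroxy carboxylate 9 (not isolated)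
Conditions: KOH, MeOH/H2O, 65 °C; CO2 to pH 8, evaporate; MeI, DMF, rt
Reagents that add atoms: potassium hydroxide [K+].[OH-]; iodomethane CI
Why: Saponification of the γ-lactone followed by O-alkylation of the carboxylate with MeI fixes the open methyl ester irreversibly; excess hydroxide is buffered first so that no alkoxide can reclose the lactone, and any lactone already methanolysed in step 6 converges on the same carboxylate.

Step 8
Reactants: 10 methyl 6α,8α-dihydroxy-14,15-dinorlabd-13(16)-yn-18-oate
Product: 11 methyl 6α,8α-bis(triethylsilyloxy)-14,15-dinorlabd-13(16)-yn-18-oate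
Conditions: TESOTf, 2,6-lutidine, CH2Cl2, −78 → 0 °C
Reagents that add atoms: triethylsilyl triflate CC[Si](CC)(CC)OS(=O)(=O)C(F)(F)F
Why: Silylation with the silyl triflate should cap both the hindered secondary 6α-OH and the tertiary 8α-OH, which keeps them out of the haloboration and mesylation steps and blocks relactonisation.

Step 9
Reactants: 11 methyl 6α,8α-bis(triethylsilyloxy)-14,15-dinorlabd-13(16)-yn-18-oate
Product: 13 methyl 13-iodo-6α,8α-bis(triethylsilyloxy)-14,15-dinorlabd-13(16)-en-18-oate, via iodoalkenyl borane 12 (not isolated)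
Conditions: B-I-9-BBN, hexane, −20 → 0 °C; AcOH, 0 °C; aq NaHCO3
Reagents that add atoms: B-iodo-9-BBN IB1C2CCCC1CCC2
Why: Haloboration of the terminal alkyne places boron on the terminal carbon and iodine on C13 (syn addition), and protonolysis of the C–B bond with acetic acid should leave the 2-iodo-1-alkene.

Step 10
Reactants: 14 L-allylglycine
Product: 15 (S)-2-hydroxypent-4-enoic acid
Conditions: NaNO2, 1 M H2SO4, 0 °C → rt
Reagents that add atoms: water O
Why: Diazotisation of the α-amino acid proceeds with retention through the α-lactone (double inversion), so the S configuration of the later butenolide carbon is taken from the chiral pool.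

Step 11
Reactants: 15 (S)-2-hydroxypent-4-enoic acid
Product: 16 (S)-2-hydroxy-N-methoxy-N-methylpent-4-enamide
Conditions: MeNHOMe·HCl, EDC·HCl, HOBt, N-methylmorpholine, CH2Cl2, 0 °C → rt
Reagents that add atoms: N,O-dimethylhydroxylamine hydrochloride CNOC.Cl
Why: Carbodiimide amide coupling of the unprotected α-hydroxy acid should give the Weinreb amide without touching the stereocentre.

Step 12
Reactants: 16 (S)-2-hydroxy-N-methoxy-N-methylpent-4-enamide
Product: 17 (S)-3-hydroxyhex-5-en-2-one
Conditions: MeMgBr (3 equiv), THF, −20 → 0 °C; cold aq NH4Cl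
Reagents that add atoms: methylmagnesium bromide C[Mg]Br
Why: Weinreb ketone synthesis: the chelated tetrahedral intermediate stops at the methyl ketone, and the magnesium alkoxide of the α-hydroxyl protects the stereocentre from enolisation until the cold quench.

Step 13
Reactants: 17 (S)-3-hydroxyhex-5-en-2-one
Product: 19 (S)-4-methyl-5-(prop-2-enyl)furan-2(5H)-one, via ester ylide 18 (not isolated)
Conditions: Ph3P=C=C=O, toluene, 90 °C
Reagents that add atoms: (triphenylphosphoranylidene)ketene O=C=C=P(c1ccccc1)(c1ccccc1)c1ccccc1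
Why: The hydroxyl adds to the Bestmann ketenylidene ylide and the resulting ester ylide closes on the methyl ketone by intramolecular Wittig reaction, which should give the 4-methylbutenolide under neutral conditions with the carbinol centre unchanged.

Step 14
Reactants: 19 (S)-4-methyl-5-(prop-2-enyl)furan-2(5H)-one
Product: 20 [(2S)-3-methyl-5-oxo-2,5-dihydrofuran-2-yl]acetaldehyde
Conditions: O3, CH2Cl2, −78 °C (Sudan III end point); PPh3, −78 °C → rt; short silica plug, used at once
Reagents that add atoms: ozone O=[O+][O-]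
Why: Ozonolysis should select the electron-rich terminal alkene over the conjugated butenolide double bond, and the neutral reductive work-up avoids β-elimination of the lactone oxygen from the β-acyloxy aldehyde.

Step 15
Reactants: 13 methyl 13-iodo-6α,8α-bis(triethylsilyloxy)-14,15-dinorlabd-13(16)-en-18-oate; 20 [(2S)-3-methyl-5-oxo-2,5-dihydrofuran-2-yl]acetaldehyde
Product: 21 (14R)-allylic alcohol (C13–C14 coupled; 6α,8α-bis-TES ether; methyl ester; S butenolide)
Conditions: CrCl2, chiral oxazoline sulfonamide ligand (Kishi type, antipode for Si-face addition), Et3N, premixed in MeCN; NiCl2·2,9-dimethylphenanthroline (cat.); 13, then 20 (1.5 equiv), THF/MeCN, rt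
Reagents that add atoms: none
Why: Asymmetric Nozaki–Hiyama–Kishi coupling: nickel inserts into the C13–I bond, transmetalation gives the alkenylchromium(III), and the chiral chromium sulfonamide complex should direct addition to the Si face of the aldehyde, giving the 14R carbinol next to the 1,1-disubstituted alkene.

Step 16
Reactants: 22 2,3-dimethylbut-2-ene
Product: 23 2-methoxyprop-2-yl hydroperoxide
Conditions: O3, MeOH/CH2Cl2, −78 °C; kept and used as a stock solution
Reagents that add atoms: ozone O=[O+][O-]; methanol CO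
Why: Ozonolysis in methanol traps the acetone carbonyl oxide as the methoxy hydroperoxide, which is the known preparation of this monoprotected hydrogen peroxide.

Step 17
Reactants: 21 (14R)-allylic alcohol
Product: 24 (14R)-allylic methanesulfonate
Conditions: MsCl, Et3N, CH2Cl2, −40 °C; cold aqueous work-up, used crude
Reagents that add atoms: methanesulfonyl chloride CS(=O)(=O)Cl
Why: Sulfonylation of the only free hydroxyl (C14) with retention should give the leaving group; both other hydroxyls are silylated.

Step 18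
Reactants: 24 (14R)-allylic methanesulfonate; 23 2-methoxyprop-2-yl hydroperoxide
Product: 25 (14S)-2-methoxyprop-2-yl peroxide (peroxyketal; bis-TES ether)
Conditions: 23 (3 equiv), CsOH·H2O (2.5 equiv), premixed in DMF, 0 °C; then 24, 0 °C
Reagents that add atoms: none
Why: SN2 alkylation of the caesium peroxide anion by the secondary allylic mesylate should invert C14 from R to S; the ketal cap prevents double alkylation and base-induced loss of the new O–O bond.

Step 19
Reactants: 25 (14S)-2-methoxyprop-2-yl peroxide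
Product: 26 CNP0324515.1
Conditions: 48% aq HF/MeCN (1:19), 0 °C → rt
Reagents that add atoms: none
Why: Mild aqueous acid should hydrolyse the peroxyketal to the hydroperoxide and cleave both triethylsilyl ethers in one operation, conditions that the hydroperoxide, the butenolide and the hindered methyl ester tolerate.

**Compound list**

1 | neoabietic acid [abieta-8(14),13(15)-dien-18-oic acid] | CC(C)=C1CC[C@@H]2[C@@]3(C)CCC[C@@](C)(C(=O)O)[C@@H]3CCC2=C1 | starting material
2 | 8,13,14-trioxo-8,14-seco-15,16,17-trinorabietan-18-oic acid (keto aldehyde acid) | O=CC(=O)CC[C@@H]1[C@@]2(C)CCC[C@@](C)(C(=O)O)[C@@H]2CCC1=O | intermediate (not isolated)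
3 | 8-oxo-14,15,16,17-tetranorlabdane-13,18-dioic acid | O=C(O)CC[C@@H]1[C@@]2(C)CCC[C@@](C)(C(=O)O)[C@@H]2CCC1=O | intermediate
4 | 14,15,16-trinorlabd-8(17)-ene-13,18-dioic acid | O=C(O)CC[C@@H]1[C@@]2(C)CCC[C@@](C)(C(=O)O)[C@@H]2CCC1=C | intermediate
5 | 13-oxo-8α,13-epoxy-14,15,16-trinorlabdan-18-oic acid (δ-lactone acid) | O=C1CC[C@@H]2[C@@]3(C)CCC[C@@](C)(C(=O)O)[C@@H]3CC[C@@]2(C)O1 | intermediate (key-step precursor)
6 | 13-oxo-8α,13-epoxy-14,15,16-trinorlabdane-18,6α-olide (bis-lactone) | O=C1CC[C@@H]2[C@@]3(C)CCC[C@@](C)(C(=O)O4)[C@@H]3[C@@H]4C[C@@]2(C)O1 | intermediate (key-step product)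
7 | 13-hydroxy-8α,13-epoxy-14,15,16-trinorlabdane-18,6α-olide (lactol, C13 epimers) | OC1CC[C@@H]2[C@@]3(C)CCC[C@@](C)(C(=O)O4)[C@@H]3[C@@H]4C[C@@]2(C)O1 | intermediate
8 | 8α-hydroxy-14,15-dinorlabd-13(16)-yne-18,6α-olide | C#CCC[C@@H]1[C@@]2(C)CCC[C@@](C)(C(=O)O3)[C@@H]2[C@@H]3C[C@@]1(C)O | intermediate
9 | potassium 6α,8α-dihydroxy-14,15-dinorlabd-13(16)-yn-18-oate | C#CCC[C@@H]1[C@@]2(C)CCC[C@@](C)(C(=O)[O-])[C@@H]2[C@@H](O)C[C@@]1(C)O.[K+] | intermediate (not isolated)
10 | methyl 6α,8α-dihydroxy-14,15-dinorlabd-13(16)-yn-18-oate | C#CCC[C@@H]1[C@@]2(C)CCC[C@@](C)(C(=O)OC)[C@@H]2[C@@H](O)C[C@@]1(C)O | intermediate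
11 | methyl 6α,8α-bis(triethylsilyloxy)-14,15-dinorlabd-13(16)-yn-18-oate | C#CCC[C@@H]1[C@@]2(C)CCC[C@@](C)(C(=O)OC)[C@@H]2[C@@H](O[Si](CC)(CC)CC)C[C@@]1(C)O[Si](CC)(CC)CC | intermediate
12 | (Z)-13-iodo-16-(9-borabicyclo[3.3.1]nonan-9-yl) alkene from 11 (iodoalkenyl borane) | I/C(CC[C@@H]1[C@@]2(C)CCC[C@@](C)(C(=O)OC)[C@@H]2[C@@H](O[Si](CC)(CC)CC)C[C@@]1(C)O[Si](CC)(CC)CC)=C\B1C2CCCC1CCC2 | intermediate (not isolated)
13 | methyl 13-iodo-6α,8α-bis(triethylsilyloxy)-14,15-dinorlabd-13(16)-en-18-oate | C=C(I)CC[C@@H]1[C@@]2(C)CCC[C@@](C)(C(=O)OC)[C@@H]2[C@@H](O[Si](CC)(CC)CC)C[C@@]1(C)O[Si](CC)(CC)CC | intermediate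
14 | L-allylglycine [(S)-2-aminopent-4-enoic acid] | N[C@@H](CC=C)C(=O)O | starting material
15 | (S)-2-hydroxypent-4-enoic acid | O[C@@H](CC=C)C(=O)O | intermediate
16 | (S)-2-hydroxy-N-methoxy-N-methylpent-4-enamide | O[C@@H](CC=C)C(=O)N(C)OC | intermediate
17 | (S)-3-hydroxyhex-5-en-2-one | O[C@@H](CC=C)C(C)=O | intermediate
18 | (3S)-2-oxohex-5-en-3-yl (triphenylphosphoranylidene)acetate (ester ylide) | C=CC[C@@H](C(C)=O)OC(=O)C=P(c1ccccc1)(c1ccccc1)c1ccccc1 | intermediate (not isolated)
19 | (S)-4-methyl-5-(prop-2-enyl)furan-2(5H)-one | C=CC[C@@H]1OC(=O)C=C1C | intermediate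
20 | [(2S)-3-methyl-5-oxo-2,5-dihydrofuran-2-yl]acetaldehyde | O=CC[C@@H]1OC(=O)C=C1C | intermediate
21 | (14R)-allylic alcohol: methyl ester, 6α,8α-bis-TES ether, C13(=CH2)–C14H(OH)–CH2–(S)-butenolide | C=C(CC[C@@H]1[C@@]2(C)CCC[C@@](C)(C(=O)OC)[C@@H]2[C@@H](O[Si](CC)(CC)CC)C[C@@]1(C)O[Si](CC)(CC)CC)[C@@H](C[C@@H]1OC(=O)C=C1C)O | intermediate
22 | 2,3-dimethylbut-2-ene | CC(C)=C(C)C | starting material
23 | 2-methoxyprop-2-yl hydroperoxide | COC(C)(C)OO | intermediate
24 | (14R)-methanesulfonate of 21 | C=C(CC[C@@H]1[C@@]2(C)CCC[C@@](C)(C(=O)OC)[C@@H]2[C@@H](O[Si](CC)(CC)CC)C[C@@]1(C)O[Si](CC)(CC)CC)[C@@H](C[C@@H]1OC(=O)C=C1C)OS(C)(=O)=O | intermediate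
25 | (14S)-2-methoxyprop-2-yl peroxide (bis-TES ether) | C=C(CC[C@@H]1[C@@]2(C)CCC[C@@](C)(C(=O)OC)[C@@H]2[C@@H](O[Si](CC)(CC)CC)C[C@@]1(C)O[Si](CC)(CC)CC)[C@H](C[C@@H]1OC(=O)C=C1C)OOC(C)(C)OC | intermediate
26 | CNP0324515.1 (methyl ester, 6α-OH, 8α-OH, 14S-hydroperoxide, S butenolide) | C=C(CC[C@@H]1[C@@]2(C)CCC[C@@](C)(C(=O)OC)[C@@H]2[C@@H](O)C[C@@]1(C)O)[C@H](C[C@@H]1OC(=O)C=C1C)OO | target

**Step count**

Total: 19 steps. Longest linear sequence: 13 steps (1–9, 15, 17, 18, 19).

**Steps most likely to fail**

Step 4 (key step). Undirected oxidation of the ring A methylenes may compete with the directed abstraction at C6, or the hindered neopentyl carboxylate may bind iron poorly and conversion may stall. Fallback by amidyl-radical 1,5-hydrogen transfer: acid 5 is converted with oxalyl chloride into the acid chloride F1 and with ammonia at 0 °C into the primary carboxamide F2. Irradiation with PhI(OAc)2/I2 forms the N-iodoamide F3, whose amidyl radical takes the 6α-hydrogen through a six-membered transition state. Oxidation of the C6 radical and capture by the amide oxygen give the iminolactone F4, which is hydrolysed on aqueous work-up to bis-lactone 6, where the route is rejoined.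

Step 18. The peroxide anion may attack the allylic system at C16 (SN2′) or act as a base (elimination towards C15, epimerisation or opening of the butenolide), and partial ionisation of the allylic mesylate would erode the C14 configuration. Fallback by an ene reaction: alcohol 21 is treated with 2-nitrobenzenesulfonylhydrazide, PPh3 and DEAD to give the N-allyl sulfonylhydrazine F5, which on warming loses sulfinate and nitrogen with 1,3-transposition to give the (13E)-trisubstituted alkene F6. Photo-oxygenation (O2, tetraphenylporphyrin, light, CH2Cl2) should abstract hydrogen from the C16 methyl on the more substituted side and place oxygen on C14, giving the bis-TES hydroperoxide F7. This has to be separated from its C14 epimer and the tertiary regioisomer. HF/MeCN then gives target 26.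

Step 15. The β-acyloxy aldehyde may lose the lactone oxygen by β-elimination in the amine-containing medium, and facial control by the chromium ligand may be incomplete. Fallback by reagent-controlled reduction: 13 and 20 are coupled without ligand or amine (CrCl2, cat. NiCl2, DMF/THF), which gives 21 mixed with its 14S epimer F8. Dess–Martin oxidation of the mixture gives the α-methylene ketone F9, and reduction with (S)-Me-CBS and catecholborane (alkenyl as the large group) returns 21.

**Further compounds**

F1 | step 4 | acid chloride of 5 | O=C1CC[C@@H]2[C@@]3(C)CCC[C@@](C)(C(=O)Cl)[C@@H]3CC[C@@]2(C)O1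
F2 | step 4 | 13-oxo-8α,13-epoxy-14,15,16-trinorlabdan-18-amide | O=C1CC[C@@H]2[C@@]3(C)CCC[C@@](C)(C(N)=O)[C@@H]3CC[C@@]2(C)O1
F3 | step 4 | N-iodo amide of F2 | O=C1CC[C@@H]2[C@@]3(C)CCC[C@@](C)(C(=O)NI)[C@@H]3CC[C@@]2(C)O1
F4 | step 4 | 18,6α-iminolactone | O=C1CC[C@@H]2[C@@]3(C)CCC[C@@](C)(C(=N)O4)[C@@H]3[C@@H]4C[C@@]2(C)O1
F5 | step 18 | (14S)-N-allyl-N-(2-nitrobenzenesulfonyl)hydrazine from 21 | C=C(CC[C@@H]1[C@@]2(C)CCC[C@@](C)(C(=O)OC)[C@@H]2[C@@H](O[Si](CC)(CC)CC)C[C@@]1(C)O[Si](CC)(CC)CC)[C@H](C[C@@H]1OC(=O)C=C1C)N(N)S(=O)(=O)c1ccccc1[N+](=O)[O-]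
F6 | step 18 | (13E)-13(14)-alkene with C16 methyl (bis-TES ether) | C/C(CC[C@@H]1[C@@]2(C)CCC[C@@](C)(C(=O)OC)[C@@H]2[C@@H](O[Si](CC)(CC)CC)C[C@@]1(C)O[Si](CC)(CC)CC)=C\C[C@@H]1OC(=O)C=C1C
F7 | step 18 | 6α,8α-bis-TES ether of 26 | C=C(CC[C@@H]1[C@@]2(C)CCC[C@@](C)(C(=O)OC)[C@@H]2[C@@H](O[Si](CC)(CC)CC)C[C@@]1(C)O[Si](CC)(CC)CC)[C@H](C[C@@H]1OC(=O)C=C1C)OO
F8 | step 15 | 14S epimer of 21 | C=C(CC[C@@H]1[C@@]2(C)CCC[C@@](C)(C(=O)OC)[C@@H]2[C@@H](O[Si](CC)(CC)CC)C[C@@]1(C)O[Si](CC)(CC)CC)[C@H](C[C@@H]1OC(=O)C=C1C)O
F9 | step 15 | 14-oxo α-methylene ketone | C=C(CC[C@@H]1[C@@]2(C)CCC[C@@](C)(C(=O)OC)[C@@H]2[C@@H](O[Si](CC)(CC)CC)C[C@@]1(C)O[Si](CC)(CC)CC)C(=O)C[C@@H]1OC(=O)C=C1C
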